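Assumption: germacrane numbering (C1–C15) is used for all locants in the discussion. Lactone 1 (anhydromevalonolactone) and both antipodes of TRIP and MIB are taken as catalogue items.

**Retrosynthetic overview**
1. Target 25 ⇒ diene alcohol 24. One peracid treatment installs both oxiranes (C1, C10, C4, C5) from the outer face of the ten-membered ring. The C8 angelate goes on just before.
2. Key disconnection C7–C8. An allylchromium made from a 3-(bromomethyl)butenolide turns C7, normally an acceptor β-carbon, into a d3 donor. It attacks the C8 aldehyde of 18, closing the carbocycle, setting C7 and C8, and unveiling the α-methylene lactone.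
3. Butenolide 16 ⇒ ring-closing metathesis of the 2-(bromomethyl)acrylate of bis-allylic alcohol 13. C5–C6 comes from an asymmetric alkenylzinc addition to acrolein (sets C6).
4. E-C4=C5 ⇒ carboalumination of alkyne 7. C2–C3 ⇒ asymmetric propargylation of Z-enal 4 (sets C2). Z-C1=C10 is inherited from lactone 1.
5. Ring order: butenolide, then ten-membered carbocycle, then the two oxiranes.

**Step 1**
Reactants: 1 4-methyl-5,6-dihydro-2H-pyran-2-one
Product: 3 (2Z)-N-methoxy-N,3-dimethyl-5-(triethylsilyloxy)pent-2-enamide, via ring-opened amide magnesium alkoxide 2 (not isolated)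
Conditions: MeNH(OMe)·HCl, i-PrMgCl, THF, −20 °C; then TESCl, imidazole (cat.), 0 °C to rt
Reagents that add atoms: N,O-dimethylhydroxylamine hydrochloride CNOC.Cl; chlorotriethylsilane CC[Si](Cl)(CC)CC
Why: Weinreb aminolysis of the lactone by the magnesium amide carries the ring-locked Z geometry of C1=C10 into the open chain, and silylating the alkoxide in the same flask prevents relactonisation.

**Step 2**
Reactants: 3 (2Z)-N-methoxy-N,3-dimethyl-5-(triethylsilyloxy)pent-2-enamide
Product: 4 (2Z)-3-methyl-5-(triethylsilyloxy)pent-2-enal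
Conditions: i-Bu2AlH, THF, −78 °C; Rochelle salt work-up
Reagents that add atoms: none
Why: Weinreb amide reduction stops at the chelated tetrahedral aluminate, so the Z-enal is released only on cold work-up, without over-reduction or Z to E drift.

**Step 3**
Reactants: 4 (2Z)-3-methyl-5-(triethylsilyloxy)pent-2-enal; 5 allenylboronic acid pinacol ester
Product: 6 (4S,5Z)-6-methyl-8-(triethylsilyloxy)oct-5-en-1-yn-4-ol
Conditions: (S)-TRIP (10 mol %), 4 Å MS, toluene, −20 °C
Reagents that add atoms: allenylboronic acid pinacol ester (5) C=C=CB1OC(C)(C)C(C)(C)O1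
Why: In this chiral phosphoric acid catalysed asymmetric propargylation the allenylboronate adds through a closed six-membered SE2' transition state to the Si face of the enal held by (S)-TRIP, which sets C2 as S and gives only the homopropargylic alcohol.

**Step 4**
Reactants: 6 (4S,5Z)-6-methyl-8-(triethylsilyloxy)oct-5-en-1-yn-4-ol
Product: 7 (4S,5Z)-4-(tert-butyldimethylsilyloxy)-6-methyl-8-(triethylsilyloxy)oct-5-en-1-yne
Conditions: TBSCl, imidazole, DMF, rt
Reagents that add atoms: tert-butyldimethylsilyl chloride CC(C)(C)[Si](C)(C)Cl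
Why: Standard imidazole-promoted silylation masks the C2 hydroxyl with a group that outlasts the primary TES ether and does not touch the stereocentre.

**Step 5**
Reactants: 7 (4S,5Z)-4-(tert-butyldimethylsilyloxy)-6-methyl-8-(triethylsilyloxy)oct-5-en-1-yne
Product: 9 (1E,4S,5Z)-4-(tert-butyldimethylsilyloxy)-1-iodo-2,6-dimethyl-8-(triethylsilyloxy)octa-1,5-diene, via dimethylalkenylalane 8 (not isolated)
Conditions: AlMe3, Cp2ZrCl2 (25 mol %), CH2Cl2, 0 °C to rt; then I2, THF, −30 °C
Reagents that add atoms: trimethylaluminium C[Al](C)C; iodine II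
Why: Negishi zirconium-catalysed carboalumination adds methyl (C15) and aluminium syn across the terminal alkyne only, and iodinolysis with retention gives the E-trisubstituted C4=C5 vinyl iodide.

**Step 6**
Reactants: 9 (1E,4S,5Z)-4-(tert-butyldimethylsilyloxy)-1-iodo-2,6-dimethyl-8-(triethylsilyloxy)octa-1,5-diene; 10 acrolein
Product: 13 (3S,4E,7S,8Z)-7-(tert-butyldimethylsilyloxy)-5,9-dimethyl-11-(triethylsilyloxy)undeca-1,4,8-trien-3-ol, via alkenyllithium 11 (not isolated), via alkenyl(butyl)zinc 12 (not isolated)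
Conditions: t-BuLi (2 equiv), Et2O, −78 °C; ZnCl2, then n-BuLi; TEEDA, (+)-MIB (10 mol %), toluene/hexanes; 10, 0 °C
Reagents that add atoms: acrolein (10) C=CC=O
Why: In this amino-alcohol-catalysed asymmetric alkenylzinc addition the olefin geometry is retained through lithium and zinc, the (+)-MIB zinc complex delivers the alkenyl group to the Re face of acrolein to set C6 as S, and TEEDA ties up LiCl so the racemic background is suppressed.

**Step 7**
Reactants: 13 (3S,4E,7S,8Z)-7-(tert-butyldimethylsilyloxy)-5,9-dimethyl-11-(triethylsilyloxy)undeca-1,4,8-trien-3-ol; 14 2-(bromomethyl)acrylic acid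
Product: 15 (3S,4E,7S,8Z)-7-(tert-butyldimethylsilyloxy)-5,9-dimethyl-11-(triethylsilyloxy)undeca-1,4,8-trien-3-yl 2-(bromomethyl)prop-2-enoate
Conditions: DCC, DMAP (5 mol %), CH2Cl2, 0 °C
Reagents that add atoms: 2-(bromomethyl)acrylic acid (14) C=C(CBr)C(=O)O
Why: Steglich esterification acylates the only free hydroxyl with retention at C6, and cold conditions with little DMAP spare the allylic bromide.

**Step 8**
Reactants: 15 (3S,4E,7S,8Z)-7-(tert-butyldimethylsilyloxy)-5,9-dimethyl-11-(triethylsilyloxy)undeca-1,4,8-trien-3-yl 2-(bromomethyl)prop-2-enoate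
Product: 16 (5R)-3-(bromomethyl)-5-[(1E,4S,5Z)-4-(tert-butyldimethylsilyloxy)-2,6-dimethyl-8-(triethylsilyloxy)octa-1,5-dienyl]furan-2(5H)-one
Conditions: second-generation Grubbs catalyst (5 mol %), CH2Cl2 (0.005 M), 40 °C
Reagents that add atoms: none
Why: In this ring-closing metathesis the ruthenium carbene loads on the only monosubstituted alkene and closes onto the acrylate to give the five-membered butenolide, the trisubstituted alkenes are spectators, and C6 keeps its geometry (the descriptor becomes R only through a priority change).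

**Step 9**
Reactants: 16 (5R)-3-(bromomethyl)-5-[(1E,4S,5Z)-4-(tert-butyldimethylsilyloxy)-2,6-dimethyl-8-(triethylsilyloxy)octa-1,5-dienyl]furan-2(5H)-one
Product: 17 (5R)-3-(bromomethyl)-5-[(1E,4S,5Z)-4-(tert-butyldimethylsilyloxy)-8-hydroxy-2,6-dimethylocta-1,5-dienyl]furan-2(5H)-one
Conditions: AcOH/THF/H2O (3:1:1), 0 °C to rt
Reagents that add atoms: none
Why: In this selective acidic desilylation the primary TES ether hydrolyses far faster than the secondary TBS ether, and the base-free medium leaves the bromide and the acidic C6–H untouched.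

**Step 10**
Reactants: 17 (5R)-3-(bromomethyl)-5-[(1E,4S,5Z)-4-(tert-butyldimethylsilyloxy)-8-hydroxy-2,6-dimethylocta-1,5-dienyl]furan-2(5H)-one
Product: 18 (3Z,5S,7E)-8-[(2R)-4-(bromomethyl)-5-oxo-2,5-dihydrofuran-2-yl]-5-(tert-butyldimethylsilyloxy)-3,7-dimethylocta-3,7-dienal
Conditions: Dess–Martin periodinane, CH2Cl2, 0 °C; used at once
Reagents that add atoms: none
Why: Dess–Martin oxidation is amine-free, so the β,γ-unsaturated aldehyde does not slip into conjugation and the allylic bromide survives.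

**Step 11 (key step)**
Reactants: 18 (3Z,5S,7E)-8-[(2R)-4-(bromomethyl)-5-oxo-2,5-dihydrofuran-2-yl]-5-(tert-butyldimethylsilyloxy)-3,7-dimethylocta-3,7-dienal
Product: 20 (1(10)Z,4E,2S,6R,7R,8S)-2-(tert-butyldimethylsilyloxy)-8-hydroxygermacra-1(10),4,11(13)-trien-12,6-olide, via allylchromium dichloride 19 (not isolated)
Conditions: CrCl2 (8 equiv), THF, rt, 18 added by syringe pump over 12 h (final 0.002 M); then H2O
Reagents that add atoms: none
Why: Proposed new method: two equivalents of divalent chromium reduce the allylic bromide to an allylchromium in which C7, normally the electrophilic β-carbon of the butenolide, becomes a homoenolate-type donor that attacks the equally electrophilic C8 aldehyde carbon through a Zimmerman–Traxler chair on the face anti to the C6 side chain (C6/C7 trans), the ring-locked E-type allyl geometry gives the C7/C8 anti relationship (7R,8S) while the double bond moves out to the C11=C13 methylene, and the closest known reactions are the intermolecular Barbier and Nozaki–Hiyama additions of 3-(bromomethyl)furan-2(5H)-one to aldehydes and the macrocyclic Nozaki–Hiyama allylations that close ten-membered germacrane rings.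

**Step 12**
Reactants: 20 (1(10)Z,4E,2S,6R,7R,8S)-2-(tert-butyldimethylsilyloxy)-8-hydroxygermacra-1(10),4,11(13)-trien-12,6-olide; 21 angelic acid
Product: 23 (1(10)Z,4E,2S,6R,7R,8S)-8-angeloyloxy-2-(tert-butyldimethylsilyloxy)germacra-1(10),4,11(13)-trien-12,6-olide, via angelic 2,4,6-trichlorobenzoic anhydride 22 (not isolated)
Conditions: 21, 2,4,6-trichlorobenzoyl chloride, Et3N, toluene, rt; then 20, toluene, 75 °C (no DMAP)
Reagents that add atoms: angelic acid (21) C/C=C(/C)C(=O)O
Why: This Yamaguchi-type mixed-anhydride acylation transfers the less hindered angeloyl group to the only free hydroxyl with retention at C8, and leaving out nucleophilic catalysts avoids Z to E isomerisation to the tiglate.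

**Step 13**
Reactants: 23 (1(10)Z,4E,2S,6R,7R,8S)-8-angeloyloxy-2-(tert-butyldimethylsilyloxy)germacra-1(10),4,11(13)-trien-12,6-olide
Product: 24 (1(10)Z,4E,2S,6R,7R,8S)-8-angeloyloxy-2-hydroxygermacra-1(10),4,11(13)-trien-12,6-olide
Conditions: HF·pyridine, pyridine, THF, 0 °C to rt
Reagents that add atoms: none
Why: Buffered fluoride desilylation frees the C2 hydroxyl without base, so the α-methylene lactone, the angelate and the 3-oxy-1,5-diene unit are not disturbed.

**Step 14**
Reactants: 24 (1(10)Z,4E,2S,6R,7R,8S)-8-angeloyloxy-2-hydroxygermacra-1(10),4,11(13)-trien-12,6-olide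
Product: 25 (1R,2S,4R,5R,6S,7R,8S,10S)-8-angeloyloxy-1,10:4,5-diepoxy-2-hydroxygermacr-11(13)-en-12,6-olide (CNP0388761.1)
Conditions: m-CPBA (2.3 equiv), CH2Cl2/aq. pH 7 phosphate buffer, 0 °C
Reagents that add atoms: m-chloroperbenzoic acid OOC(=O)c1cccc(Cl)c1
Why: In this Prilezhaev epoxidation with Henbest direction only the two electron-rich ring alkenes react, each from the outer face of the macrocycle, which at C1=C10 is the face carrying the hydrogen-bonding C2 hydroxyl in the A1,3-minimised conformer (threo, 1R,10S) and at C4=C5 is the face syn to the lactone oxygen on C6 (4R,5R), the same sense as in costunolide-type 4,5-epoxidations.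

**Compound list**
1 | 4-methyl-5,6-dihydro-2H-pyran-2-one | CC1=CC(=O)OCC1 | starting material
2 | chloromagnesium alkoxide of (2Z)-5-hydroxy-N-methoxy-N,3-dimethylpent-2-enamide | CON(C)C(=O)/C=C(/C)CCO[Mg]Cl | intermediate
3 | (2Z)-N-methoxy-N,3-dimethyl-5-(triethylsilyloxy)pent-2-enamide | CON(C)C(=O)/C=C(/C)CCO[Si](CC)(CC)CC | intermediate
4 | (2Z)-3-methyl-5-(triethylsilyloxy)pent-2-enal | O=C/C=C(/C)CCO[Si](CC)(CC)CC | intermediate
5 | allenylboronic acid pinacol ester | C=C=CB1OC(C)(C)C(C)(C)O1 | starting material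
6 | (4S,5Z)-6-methyl-8-(triethylsilyloxy)oct-5-en-1-yn-4-ol | C#CC[C@H](O)/C=C(/C)CCO[Si](CC)(CC)CC | intermediate
7 | (4S,5Z)-4-(tert-butyldimethylsilyloxy)-6-methyl-8-(triethylsilyloxy)oct-5-en-1-yne | C#CC[C@H](O[Si](C)(C)C(C)(C)C)/C=C(/C)CCO[Si](CC)(CC)CC | intermediate
8 | dimethyl[(1E,4S,5Z)-4-(tert-butyldimethylsilyloxy)-2,6-dimethyl-8-(triethylsilyloxy)octa-1,5-dienyl]alane | C[Al](C)/C=C(\C)C[C@H](O[Si](C)(C)C(C)(C)C)/C=C(/C)CCO[Si](CC)(CC)CC | intermediate
9 | (1E,4S,5Z)-4-(tert-butyldimethylsilyloxy)-1-iodo-2,6-dimethyl-8-(triethylsilyloxy)octa-1,5-diene | I/C=C(\C)C[C@H](O[Si](C)(C)C(C)(C)C)/C=C(/C)CCO[Si](CC)(CC)CC | intermediate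
10 | acrolein | C=CC=O | starting material
11 | [(1E,4S,5Z)-4-(tert-butyldimethylsilyloxy)-2,6-dimethyl-8-(triethylsilyloxy)octa-1,5-dienyl]lithium | [Li]/C=C(\C)C[C@H](O[Si](C)(C)C(C)(C)C)/C=C(/C)CCO[Si](CC)(CC)CC | intermediate
12 | butyl[(1E,4S,5Z)-4-(tert-butyldimethylsilyloxy)-2,6-dimethyl-8-(triethylsilyloxy)octa-1,5-dienyl]zinc | CCCC[Zn]/C=C(\C)C[C@H](O[Si](C)(C)C(C)(C)C)/C=C(/C)CCO[Si](CC)(CC)CC | intermediate
13 | (3S,4E,7S,8Z)-7-(tert-butyldimethylsilyloxy)-5,9-dimethyl-11-(triethylsilyloxy)undeca-1,4,8-trien-3-ol | C=C[C@H](O)/C=C(\C)C[C@H](O[Si](C)(C)C(C)(C)C)/C=C(/C)CCO[Si](CC)(CC)CC | intermediate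
14 | 2-(bromomethyl)acrylic acid | C=C(CBr)C(=O)O | starting material
15 | (3S,4E,7S,8Z)-7-(tert-butyldimethylsilyloxy)-5,9-dimethyl-11-(triethylsilyloxy)undeca-1,4,8-trien-3-yl 2-(bromomethyl)prop-2-enoate | C=C(CBr)C(=O)O[C@@H](C=C)/C=C(\C)C[C@H](O[Si](C)(C)C(C)(C)C)/C=C(/C)CCO[Si](CC)(CC)CC | intermediate
16 | (5R)-3-(bromomethyl)-5-[(1E,4S,5Z)-4-(tert-butyldimethylsilyloxy)-2,6-dimethyl-8-(triethylsilyloxy)octa-1,5-dienyl]furan-2(5H)-one | O=C1O[C@@H](C=C1CBr)/C=C(\C)C[C@H](O[Si](C)(C)C(C)(C)C)/C=C(/C)CCO[Si](CC)(CC)CC | intermediate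
17 | (5R)-3-(bromomethyl)-5-[(1E,4S,5Z)-4-(tert-butyldimethylsilyloxy)-8-hydroxy-2,6-dimethylocta-1,5-dienyl]furan-2(5H)-one | O=C1O[C@@H](C=C1CBr)/C=C(\C)C[C@H](O[Si](C)(C)C(C)(C)C)/C=C(/C)CCO | intermediate
18 | (3Z,5S,7E)-8-[(2R)-4-(bromomethyl)-5-oxo-2,5-dihydrofuran-2-yl]-5-(tert-butyldimethylsilyloxy)-3,7-dimethylocta-3,7-dienal | O=C1O[C@@H](C=C1CBr)/C=C(\C)C[C@H](O[Si](C)(C)C(C)(C)C)/C=C(/C)CC=O | intermediate
19 | dichloro{[(5R)-5-((1E,4S,5Z)-4-(tert-butyldimethylsilyloxy)-2,6-dimethyl-8-oxoocta-1,5-dienyl)-2-oxo-2,5-dihydrofuran-3-yl]methyl}chromium | O=C1O[C@@H](C=C1C[Cr](Cl)Cl)/C=C(\C)C[C@H](O[Si](C)(C)C(C)(C)C)/C=C(/C)CC=O | intermediate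
20 | (1(10)Z,4E,2S,6R,7R,8S)-2-(tert-butyldimethylsilyloxy)-8-hydroxygermacra-1(10),4,11(13)-trien-12,6-olide | O[C@H]1C/C(C)=C\[C@@H](O[Si](C)(C)C(C)(C)C)C/C(C)=C/[C@H]2OC(=O)C(=C)[C@H]12 | intermediate
21 | angelic acid, (2Z)-2-methylbut-2-enoic acid | C/C=C(/C)C(=O)O | starting material
22 | angelic 2,4,6-trichlorobenzoic anhydride | C/C=C(/C)C(=O)OC(=O)c1c(Cl)cc(Cl)cc1Cl | intermediate
23 | (1(10)Z,4E,2S,6R,7R,8S)-8-angeloyloxy-2-(tert-butyldimethylsilyloxy)germacra-1(10),4,11(13)-trien-12,6-olide | C/C=C(/C)C(=O)O[C@H]1C/C(C)=C\[C@@H](O[Si](C)(C)C(C)(C)C)C/C(C)=C/[C@H]2OC(=O)C(=C)[C@H]12 | intermediate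
24 | (1(10)Z,4E,2S,6R,7R,8S)-8-angeloyloxy-2-hydroxygermacra-1(10),4,11(13)-trien-12,6-olide | C/C=C(/C)C(=O)O[C@H]1C/C(C)=C\[C@@H](O)C/C(C)=C/[C@H]2OC(=O)C(=C)[C@H]12 | intermediate
25 | (1R,2S,4R,5R,6S,7R,8S,10S)-8-angeloyloxy-1,10:4,5-diepoxy-2-hydroxygermacr-11(13)-en-12,6-olide (CNP0388761.1) | C=C1C(=O)O[C@H]2[C@H]1[C@@H](OC(=O)/C(C)=C\C)C[C@]1(C)O[C@@H]1[C@@H](O)C[C@@]1(C)O[C@H]21 | target

**Total step count:** 14. **Longest linear sequence:** 14 (from 1).

**Steps most likely to fail**

The macrocyclisation (step 11) is the largest risk.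
- Failure modes: the allylchromium can be protonated, or it can fragment by vinylogous loss of the C6 carboxylate. Ten-membered closure is slow. The chromium alkoxide could also translactonise to O8.
- Fallback, setting out from 18: treat it under the same high dilution with B2pin2 and Pd2(dba)3 (2.5 mol %) in THF at 60 °C. This replaces the reducible carbon–metal bond by a covalent boronate. The (3Z,5S,7E)-5-(tert-butyldimethylsilyloxy)-3,7-dimethyl-8-{(2R)-5-oxo-4-[(pinacolboryl)methyl]-2,5-dihydrofuran-2-yl}octa-3,7-dienal F1 closes by thermal allylboration. The chair is of the same type and should give the same anti and trans outcome.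
- Aqueous work-up brings the route back at 20.

The asymmetric alkenylzinc addition (step 6) may give low selectivity, because acrolein is small and lithium salts promote a racemic pathway.
- Fallback, setting out from 9: couple it with 10 without chiral control (CrCl2, NiCl2 cat., DMF). This gives the C6-epimeric alcohol mixture (3RS,4E,7S,8Z)-7-(tert-butyldimethylsilyloxy)-5,9-dimethyl-11-(triethylsilyloxy)undeca-1,4,8-trien-3-ol F2.
- F2 is then resolved by Sharpless kinetic resolution: Ti(OiPr)4, D-(−)-DIPT, t-BuOOH (0.6 equiv), 4 Å MS, CH2Cl2, −20 °C.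
- Only the 3R epimer is oxidised, giving (3R,4R,5R,7S,8Z)-4,5-epoxy-7-(tert-butyldimethylsilyloxy)-5,9-dimethyl-11-(triethylsilyloxy)undeca-1,8-dien-3-ol F3. This is removed by chromatography, and the unreacted alcohol is 13.

The double epoxidation (step 14) relies on the conformation of a Z,E ten-membered ring. One alkene may show the wrong face, or the monoepoxide may cyclise across the ring.
- Fallback, setting out from 24: split the event and switch the second oxidation to reagent control.
- First, VO(acac)2/t-BuOOH (CH2Cl2, 0 °C) epoxidises only the allylic C1=C10 bond under hydroxyl direction. The product is (1R,2S,4E,6R,7R,8S,10S)-8-angeloyloxy-1,10-epoxy-2-hydroxygermacra-4,11(13)-dien-12,6-olide F4.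
- Second, the D-fructose-derived Shi ketone with Oxone (buffered MeCN/dimethoxymethane/H2O, 0 °C) imposes the 4R,5R oxirane on the E-trisubstituted alkene. The route returns at 25.

**Further compounds**
F1 | step 11 | (3Z,5S,7E)-5-(tert-butyldimethylsilyloxy)-3,7-dimethyl-8-{(2R)-5-oxo-4-[(pinacolboryl)methyl]-2,5-dihydrofuran-2-yl}octa-3,7-dienal | O=C1O[C@@H](C=C1CB2OC(C)(C)C(C)(C)O2)/C=C(\C)C[C@H](O[Si](C)(C)C(C)(C)C)/C=C(/C)CC=O
F2 | step 6 | (3RS,4E,7S,8Z)-7-(tert-butyldimethylsilyloxy)-5,9-dimethyl-11-(triethylsilyloxy)undeca-1,4,8-trien-3-ol (C3 epimer mixture) | C=CC(O)/C=C(\C)C[C@H](O[Si](C)(C)C(C)(C)C)/C=C(/C)CCO[Si](CC)(CC)CC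
F3 | step 6 | (3R,4R,5R,7S,8Z)-4,5-epoxy-7-(tert-butyldimethylsilyloxy)-5,9-dimethyl-11-(triethylsilyloxy)undeca-1,8-dien-3-ol | C=C[C@@H](O)[C@H]1O[C@]1(C)C[C@H](O[Si](C)(C)C(C)(C)C)/C=C(/C)CCO[Si](CC)(CC)CC
F4 | step 14 | (1R,2S,4E,6R,7R,8S,10S)-8-angeloyloxy-1,10-epoxy-2-hydroxygermacra-4,11(13)-dien-12,6-olide | C/C=C(/C)C(=O)O[C@H]1C[C@]3(C)O[C@@H]3[C@@H](O)C/C(C)=C/[C@H]2OC(=O)C(=C)[C@H]12
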